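**Plan**

- Ring A is the 2-hydroxy-4-methoxy-6-propylbenzoyl unit (C1 carries the carbonyl) and ring B is the 5-pentylpyrogallol unit (O1 acylated, O2 and O3 free). The ester carbonyl is a single carbon atom between C1 of ring A and O1 of ring B, so it can be brought in as carbon monoxide.
- Retrosynthesis: the 2-O-methyl ether of ring A and an O2/O3 acetonide of ring B are put back first. Both bonds of the carbonyl carbon (ring A C1–CO and CO–O1) are then cut, leaving a ring A iodide, CO and a ring B phenol. The propyl and pentyl chains are cut from the rings as Grignard reagents.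
- Forward: no ring is built, since both benzene rings are bought. Kumada coupling and iodination give the iodide (2 steps); Kumada coupling, demethylation and ketalisation give the phenol (3 steps). The three components are joined in one operation, then the ketal is hydrolysed and the methoxy group ortho to the carbonyl is cleaved.
- Stereochemistry: the target has no stereocentre and no stereogenic double bond, so nothing has to be controlled.

Key step: step 6

**Route**

Step 1
Reactants: 1 1-bromo-3,5-dimethoxybenzene; 2 n-propylmagnesium bromide
Product: 3 1,3-dimethoxy-5-propylbenzene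
Conditions: NiCl2(dppp) (2 mol %), THF, 0 °C to reflux; aq. NH4Cl
Reagents that add atoms: none
Why: Kumada–Tamao–Corriu coupling, in which zerovalent nickel formed from NiCl2(dppp) and the Grignard reagent adds to the C–Br bond, transmetalates and eliminates reductively, the chelating dppp keeping the n-propyl group unbranched.

Step 2
Reactants: 3 1,3-dimethoxy-5-propylbenzene
Product: 4 2-iodo-1,5-dimethoxy-3-propylbenzene
Conditions: NIS (1.05 equiv), TFA (cat.), MeCN, 0 °C to rt, dark
Reagents that add atoms: N-iodosuccinimide, O=C1CCC(=O)N1I
Why: Electrophilic aromatic iodination of a 5-alkylresorcinol dimethyl ether should take place para to one methoxy group (between propyl and the other methoxy) in preference to the site between the two methoxy groups, and the two such positions are equivalent by symmetry, so one mono-iodide is expected.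

Step 3
Reactants: 5 5-bromo-1,2,3-trimethoxybenzene; 6 n-pentylmagnesium bromide
Product: 7 1,2,3-trimethoxy-5-pentylbenzene
Conditions: NiCl2(dppp) (2 mol %), THF/Et2O, 0 °C to reflux; aq. NH4Cl
Reagents that add atoms: none
Why: Kumada–Tamao–Corriu coupling of an aryl bromide with a primary alkyl Grignard reagent, as in step 1; the methyl ethers are inert to the nickel–dppp catalyst.

Step 4
Reactants: 7 1,2,3-trimethoxy-5-pentylbenzene
Product: 8 5-pentylbenzene-1,2,3-triol
Conditions: BBr3 (4 equiv), CH2Cl2, −78 °C to rt; H2O (under argon)
Reagents that add atoms: none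
Why: BBr3 cleavage of aryl methyl ethers (boron–oxygen adduct, bromide attack at methyl, hydrolysis of the aryl borates) should remove all three methyl groups; the air-sensitive triol is carried on without delay.

Step 5
Reactants: 8 5-pentylbenzene-1,2,3-triol
Product: 9 2,2-dimethyl-6-pentyl-1,3-benzodioxol-4-ol
Conditions: 2,2-dimethoxypropane, p-TsOH (cat.), toluene, reflux, 4 Å molecular sieves (removal of MeOH)
Reagents that add atoms: 2,2-dimethoxypropane, COC(C)(C)OC
Why: Acid-catalysed transketalisation closes the five-membered isopropylidene ketal on two adjacent phenolic oxygens, as known for pyrogallol; the two adjacent pairs are equivalent by symmetry, so a single ketal with one free hydroxyl (O1) should result.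

Step 6
Reactants: 4 2-iodo-1,5-dimethoxy-3-propylbenzene; 10 carbon monoxide; 9 2,2-dimethyl-6-pentyl-1,3-benzodioxol-4-ol
Product: 11 2,2-dimethyl-6-pentyl-1,3-benzodioxol-4-yl 2,4-dimethoxy-6-propylbenzoate
Conditions: Pd(OAc)2 (5 mol %), Xantphos (6 mol %), Et3N (3 equiv), CO (5 bar), dry toluene, 100 °C
Reagents that add atoms: none
Why: Zerovalent palladium formed from Pd(OAc)2 and Xantphos adds oxidatively to the C–I bond of 4, CO inserts into the crowded aryl–palladium bond to give a divalent aroylpalladium iodide, the triethylammonium phenoxide of 9 takes the place of iodide, and C–O reductive elimination releases ester 11 and zerovalent palladium. The closest known reaction type is the palladium-catalysed aryloxycarbonylation (Heck-type carbonylation) of aryl iodides with phenols under CO. No ring is closed and no stereocentre is made; the step forms the two skeletal bonds ring A C1–C(=O) and C(=O)–O1 of ring B. The selectivity needed is carbonylative coupling in preference to direct diaryl ether formation, hydrodeiodination or capture of the acyl group by water; CO pressure, the wide bite angle of Xantphos, the reluctance of a di-ortho-substituted arylpalladium phenoxide to eliminate directly and dry conditions should secure it. Site selectivity on ring B follows from the ketal, which leaves O1 as the only free hydroxyl, and the symmetry of arene 3 has already fixed the position of the iodine on ring A.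

Step 7
Reactants: 11 2,2-dimethyl-6-pentyl-1,3-benzodioxol-4-yl 2,4-dimethoxy-6-propylbenzoate
Product: 12 2,3-dihydroxy-5-pentylphenyl 2,4-dimethoxy-6-propylbenzoate
Conditions: TFA/CH2Cl2/H2O (10:10:1), 0 °C to rt, under argon
Reagents that add atoms: none
Why: Acid-catalysed ketal hydrolysis by way of the aryloxy-stabilised oxocarbenium ion frees the catechol, while the di-ortho-substituted benzoate is too hindered for acyl transfer to the neighbouring O2 under these non-basic conditions.

Step 8
Reactants: 12 2,3-dihydroxy-5-pentylphenyl 2,4-dimethoxy-6-propylbenzoate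
Product: 13 Peruvinide C (2,3-dihydroxy-5-pentylphenyl 2-hydroxy-4-methoxy-6-propylbenzoate)
Conditions: BCl3 (4 equiv), CH2Cl2, −78 °C to 0 °C; aq. HCl
Reagents that add atoms: none
Why: Chelation-controlled Lewis acid ether cleavage: boron bridges the ester carbonyl oxygen and the ortho methoxy oxygen in a six-membered chelate and chloride removes that methyl group only, the unchelated 4-methoxy group staying intact; the catechol consumes one equivalent of BCl3 as a cyclic borate that is hydrolysed on work-up.

**Compound list**

1 | 1-bromo-3,5-dimethoxybenzene | COc1cc(Br)cc(OC)c1 | starting material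
2 | n-propylmagnesium bromide (commercial solution) | CCC[Mg]Br | starting material
3 | 1,3-dimethoxy-5-propylbenzene | CCCc1cc(OC)cc(OC)c1 | intermediate
4 | 2-iodo-1,5-dimethoxy-3-propylbenzene | CCCc1cc(OC)cc(OC)c1I | intermediate
5 | 5-bromo-1,2,3-trimethoxybenzene | COc1cc(Br)cc(OC)c1OC | starting material
6 | n-pentylmagnesium bromide (commercial solution) | CCCCC[Mg]Br | starting material
7 | 1,2,3-trimethoxy-5-pentylbenzene | CCCCCc1cc(OC)c(OC)c(OC)c1 | intermediate
8 | 5-pentylbenzene-1,2,3-triol | CCCCCc1cc(O)c(O)c(O)c1 | intermediate
9 | 2,2-dimethyl-6-pentyl-1,3-benzodioxol-4-ol | CCCCCc1cc(O)c2OC(C)(C)Oc2c1 | intermediate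
10 | carbon monoxide | [C-]#[O+] | starting material
11 | 2,2-dimethyl-6-pentyl-1,3-benzodioxol-4-yl 2,4-dimethoxy-6-propylbenzoate | CCCCCc1cc2OC(C)(C)Oc2c(OC(=O)c2c(OC)cc(OC)cc2CCC)c1 | intermediate
12 | 2,3-dihydroxy-5-pentylphenyl 2,4-dimethoxy-6-propylbenzoate | CCCCCc1cc(O)c(O)c(OC(=O)c2c(OC)cc(OC)cc2CCC)c1 | intermediate
13 | Peruvinide C, 2,3-dihydroxy-5-pentylphenyl 2-hydroxy-4-methoxy-6-propylbenzoate (achiral) | CCCCCc1cc(O)c(O)c(OC(=O)c2c(O)cc(OC)cc2CCC)c1 | target

**Count**

Total step count: 8.
Longest linear sequence: 6 steps (steps 3, 4, 5, 6, 7, 8, from 5-bromo-1,2,3-trimethoxybenzene); the ring A branch (steps 1 and 2) joins at step 6.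

**Steps most likely to fail**

1. Step 6. Turnover may stall at the hindered aroylpalladium stage because the phenoxide is captured slowly, so that hydrodeiodination or hydrolysis of the acyl group takes over. Fallback from iodide 4: iodine–lithium exchange (n-BuLi, THF, −78 °C) should give (2,4-dimethoxy-6-propylphenyl)lithium F1, which is trapped with CO2 and acidified with aq. HCl to 2,4-dimethoxy-6-propylbenzoic acid F2. With (CF3CO)2O in dry toluene at rt this forms 2,4-dimethoxy-6-propylbenzoic trifluoroacetic anhydride F3 in the flask, which acylates phenol 9 through the hindered acylium ion. The sequence comes back to the route at ester 11.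

2. Step 8. The ether cleavage may lose its selectivity (attack on the 4-methoxy group), or the Lewis acid may break the acyl–oxygen bond of the electron-rich, hindered aryl ester. Fallback, again from iodide 4 and passing through the lithium compound F1 and acid F2 as described above: BCl3 in CH2Cl2 cleaves the ether ortho to the carboxyl group before any aryl ester is present and should give 2-hydroxy-4-methoxy-6-propylbenzoic acid F4. Carbodiimide condensation with phenol 9 (DCC, toluene, rt), in which the hydrogen-bonded ortho hydroxyl does not compete, should give 2,2-dimethyl-6-pentyl-1,3-benzodioxol-4-yl 2-hydroxy-4-methoxy-6-propylbenzoate F5. Ketal hydrolysis under the conditions of step 7 comes back to the route at target 13.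

3. Step 7. Under the acid needed to open the catechol ketal, the acyl group may migrate to the neighbouring O2, the ester may cleave by an acylium pathway, or the freed catechol may oxidise in air. Fallback from triol 8: heating with dichlorodiphenylmethane (neat, 170 °C) should give 6-pentyl-2,2-diphenyl-1,3-benzodioxol-4-ol F6. Carbonylative coupling with 4 and 10 under the conditions of step 6 should give 6-pentyl-2,2-diphenyl-1,3-benzodioxol-4-yl 2,4-dimethoxy-6-propylbenzoate F7. Hydrogenolysis (H2, Pd/C, EtOAc/THF, rt) removes this ketal under neutral conditions and comes back to the route at catechol 12.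

**Further compounds**

F1 | step 6 | (2,4-dimethoxy-6-propylphenyl)lithium | [Li]c1c(CCC)cc(OC)cc1OC
F2 | step 6 | 2,4-dimethoxy-6-propylbenzoic acid | CCCc1cc(OC)cc(OC)c1C(=O)O
F3 | step 6 | 2,4-dimethoxy-6-propylbenzoic trifluoroacetic anhydride | CCCc1cc(OC)cc(OC)c1C(=O)OC(=O)C(F)(F)F
F4 | step 8 | 2-hydroxy-4-methoxy-6-propylbenzoic acid | CCCc1cc(OC)cc(O)c1C(=O)O
F5 | step 8 | 2,2-dimethyl-6-pentyl-1,3-benzodioxol-4-yl 2-hydroxy-4-methoxy-6-propylbenzoate | CCCCCc1cc2OC(C)(C)Oc2c(OC(=O)c2c(O)cc(OC)cc2CCC)c1
F6 | step 7 | 6-pentyl-2,2-diphenyl-1,3-benzodioxol-4-ol | CCCCCc1cc(O)c2OC(c3ccccc3)(c3ccccc3)Oc2c1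
F7 | step 7 | 6-pentyl-2,2-diphenyl-1,3-benzodioxol-4-yl 2,4-dimethoxy-6-propylbenzoate | CCCCCc1cc2OC(c3ccccc3)(c3ccccc3)Oc2c(OC(=O)c2c(OC)cc(OC)cc2CCC)c1
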